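The south-west run with 2 equiv of free base and the west run with 4 equiv ended after 3.00 d with 5.5 % and 5.8 % of the electrophile left, a gap of 0.3 percentage points against a scatter of 1 point, so I took the free base out of my reckoning.

the same everywhere: electrophile 10 mM; nucleophile 1.05 equiv
- south-west: free base 2 equiv; scavenger 1.5 equiv; run made earlier
- west: free base 4 equiv; scavenger 1.5 equiv; run made earlier
- beta: free base 1.50 equiv; scavenger 1.50 equiv; time 3.0 d
- theta: free base 3.00 equiv; scavenger 1.50 equiv; time 3.0 d

| run | time / d | electrophile / % | product / % |
|---|---|---|---|
| south-west | 0.833 | 27.5 | 73.4 |
| south-west | 1.67 | 13.6 | 89.8 |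
| south-west | 2.50 | 8.1 | 92.5 |
| south-west | 3.00 | 5.5 | 92.6 |
| west | 0.250 | 51.4 | 46.9 |
| west | 0.500 | 38.3 | 62.1 |
| west | 1.25 | 14.6 | 84.2 |
| west | 3.00 | 5.8 | 95.6 |

(readings scatter by 1 percentage point)

- part of the electrophile that has reacted at the end, beta
- part of the electrophile that has reacted at the end, theta
- what raising the equivalents of free base from its lowest to its highest value here does to the part of the electrophile that has reacted (changes below 5 percentage points count as none) (no change / it rises / it falls)

- the numbers in the tables scatter with a standard deviation of 1 points

I wrote f for the fraction of the charged electrophile left. The nucleophile, charged in an excess x of 0.0500 over the electrophile, the limiting reagent, then stands at f + x. Integrating df/dt = −κf(f + x) gave κt = ln[(f + x)/(f(1 + x))]/x. The mean end reading, 5.65 %, gave 3.90 /d for κ, the clock constant: the daily fall of f per unit of f(f + x).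

The ladder ran from quick to slow. At the first west reading, 0.250 d, the electrophile and product readings summed to 98.3 %, so I counted the electrophile lost as product. Next, the clock put half the electrophile gone at 0.239 d, and the west run read 51.4 % left at 0.250 d. The last rung was the tail: by the clock, each electrophile's daily chance fell from 4.09 /d to 0.415 /d, ten times lower. Beta and theta share the runs' charges of electrophile and nucleophile and their end time, so I expected 94.3 % reacted in both.

The forecast gave 94 % (89 % to 96 %) for beta, 94.3 % (92.5 % to 96 %) for theta, and no change, holding that “the base is not in the rate law here”. Mine stood 0.35 points above it for beta.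

The flasks gave 94.1 % for beta and 94.6 % for theta, a change of 0.49 points, so no change.

    acid set free + free base ⇌ idle adduct, settled at all times (K = 180 /M)
    electrophile + nucleophile → acid set free + product (k = 22.0 /M/h)
    nucleophile + acid set free ⇌ protonated nucleophile, settled at all times (K = 76000 /M)
    acid set free + free base ⇌ salt of the base (K = 3.10 × 10⁶ /M, k = 360 /M/h)
    acid set free + scavenger → scavenged by-product (k = 1400 /M/h)

In beta, with each step taken alone at the concentrations as charged, the acid set free had a forward half-life of 0.13 h with free base, against 0.13 d for the electrophile with nucleophile. The neighbour flask, theta with 25 mM of electrophile and the same equivalents, kept x, and I scaled κ with the charge to 9.75 /d. Solving the clock for f gives x/[(1 + x)exp(xκt) − 1], which is 1.41 % at 3.0 d. The neighbour flask held 1.24 % of its electrophile at 3.00 d.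

The numbers in the tables were computed with made-up constants; the scatter is artificial.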